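**Retrosynthetic overview**

- The target is read as epiguibourtinidol-(4β→8)-epicatechin: upper unit 2R,3R,4R (2,3-cis-3,4-trans), lower unit 2R,3R (2,3-cis). The last step is hydrogenolysis of its hepta-O-benzyl ether.
- The lower pyran ring (O1–C2–C3–C4–C4a–C8a of the epicatechin unit) is closed last, by C4–C4a bond formation: gold-catalysed oxidative cyclisation of an aryl 1-arylpropargyl ether gives the flavan-3-one. A dynamic-kinetic-resolution hydrogenation then sets C2/C3 (2R,3R, cis) and removes the ketone oxidation level.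
- Enabling feature: in the lower unit O1 carries the chain C2–C3(O)–C4, which ends on C4a. C4a is the only free carbon ortho to O1 (the other, C8, holds the interflavan bond) and is ortho/para to O1, O5 and O7. A propargyl ether therefore maps onto the ring: propargylic C → C2, internal alkyne C → C3=O, terminal alkyne C → C4.
- The ether comes from a Mitsunobu reaction of a 2-(flavan-4-yl)phenol with a propargylic alcohol. The interflavan C4–C8 bond comes from Friedel–Crafts attack of 3,5-bis(benzyloxy)phenol on the upper-unit C4 cation, anti to O3.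
- The upper unit is built by the same propargyl ether / flavan-3-one / hydrogenation sequence on 3-(benzyloxy)phenol. Ring order: upper pyran ring (step 3), then lower pyran ring (step 10); all benzene rings are bought.

Key step: step 10

Remark on the chemistry: 3,5-bis(benzyloxy)phenol is taken as purchasable. In steps 4 and 11 the catalyst enantiomer is the one that gives the (3R)-alcohol; (S)-XylBINAP/(S)-DAIPEN is written as the working choice and is exchanged for its mirror image if the sense of induction is the opposite.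

**Route**

Step 1
Reactants: 1 4-(benzyloxy)benzaldehyde; 2 ethynylmagnesium bromide
Product: 3 rac-1-[4-(benzyloxy)phenyl]prop-2-yn-1-ol
Conditions: HC≡CMgBr (1.3 equiv), THF, 0 °C to rt; aq. NH4Cl
Reagents that add atoms: none
Why: Grignard addition of the acetylide to the aldehyde gives the secondary propargylic alcohol, used as the racemate because this carbon becomes the stereolabile C2 of ketone 6.

Step 2
Reactants: 3 rac-1-[4-(benzyloxy)phenyl]prop-2-yn-1-ol; 4 3-(benzyloxy)phenol
Product: 5 rac-1-(benzyloxy)-3-({1-[4-(benzyloxy)phenyl]prop-2-yn-1-yl}oxy)benzene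
Conditions: PPh3, DIAD, THF, 0 °C to rt
Reagents that add atoms: none
Why: Mitsunobu etherification joins the phenol oxygen to the activated propargylic carbon, and the new stereocentre is left racemic on purpose since it is equilibrated in step 4.

Step 3
Reactants: 5 rac-1-(benzyloxy)-3-({1-[4-(benzyloxy)phenyl]prop-2-yn-1-yl}oxy)benzene
Product: 6 rac-7-(benzyloxy)-2-[4-(benzyloxy)phenyl]chroman-3-one
Conditions: Me4tBuXPhosAuNTf2 (5 mol%), 2,6-dichloropyridine N-oxide (1.5 equiv), DCE, rt
Reagents that add atoms: 2,6-dichloropyridine N-oxide, [O-][n+]1c(Cl)cccc1Cl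
Why: Gold-catalysed oxidation of the terminal alkyne by the N-oxide gives an α-oxo gold carbene that is captured by the ortho carbon of the aryl ether (the known oxidative cyclisation of aryl propargyl ethers to chroman-3-ones), attack para to the benzyloxy group being preferred over the hindered carbon between the two oxygens; no stereocentre is set.

Step 4
Reactants: 6 rac-7-(benzyloxy)-2-[4-(benzyloxy)phenyl]chroman-3-one
Product: 7 (2R,3R)-7-(benzyloxy)-2-[4-(benzyloxy)phenyl]chroman-3-ol (2,3-cis; 7,4'-di-O-benzyl-epiguibourtinidol)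
Conditions: trans-RuCl2[(S)-XylBINAP][(S)-DAIPEN] (1 mol%), t-BuOK (10 mol%), H2 (10 atm), i-PrOH/toluene, 25 °C
Reagents that add atoms: none
Why: Noyori asymmetric hydrogenation with dynamic kinetic resolution, as for racemic α-aryl and α-aryloxy cycloalkanones: C2–H, α to the ketone and flanked by aryl and aryloxy groups, epimerises through the enolate faster than reduction, and the catalyst reduces the (2R)-ketone with hydride delivery trans to the 2-aryl group, which sets C3 (R) cis to C2 (R).

Step 5
Reactants: 7 (2R,3R)-7-(benzyloxy)-2-[4-(benzyloxy)phenyl]chroman-3-ol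
Product: 8 (2R,3R)-3,7-bis(benzyloxy)-2-[4-(benzyloxy)phenyl]chromane
Conditions: NaH, BnBr, TBAI (cat.), DMF, 0 °C to rt
Reagents that add atoms: benzyl bromide, BrCc1ccccc1
Why: Williamson etherification protects O3 as a benzyl ether that falls in the final hydrogenolysis and keeps this hydroxyl out of the Mitsunobu and gold steps; no stereocentre is touched.

Step 6
Reactants: 8 (2R,3R)-3,7-bis(benzyloxy)-2-[4-(benzyloxy)phenyl]chromane
Product: 9 3,7-bis(benzyloxy)-2-[4-(benzyloxy)phenyl]-4-(2-ethoxyethoxy)chromane, 2,3-cis-3,4-trans (2R and 3 as in 8; the 4-alkoxy group on the face opposite to the 3-benzyloxy and 2-aryl groups, 4β)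
Conditions: DDQ (2 equiv), 2-ethoxyethanol (5 equiv), CH2Cl2, rt
Reagents that add atoms: 2-ethoxyethanol, CCOCCO
Why: DDQ abstracts hydride from C4, the benzylic position activated by O1 (ortho) and the 7-benzyloxy group (para), and the alcohol traps the cation anti to the 3-benzyloxy group (oxidative benzylic etherification as used for C4 activation of flavan-3-ols); this C4 configuration is lost again in step 7.

Step 7
Reactants: 9 3,7-bis(benzyloxy)-2-[4-(benzyloxy)phenyl]-4-(2-ethoxyethoxy)chromane (2,3-cis-3,4-trans); 10 3,5-bis(benzyloxy)phenol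
Product: 11 3,5-bis(benzyloxy)-2-{(2R,3R,4R)-3,7-bis(benzyloxy)-2-[4-(benzyloxy)phenyl]chroman-4-yl}phenol
Conditions: 10 (3 equiv), TMSOTf (20 mol%), CH2Cl2, −40 to 0 °C
Reagents that add atoms: none
Why: Lewis acid ionisation of the 4-alkoxy group and Friedel–Crafts alkylation: the flavan-4-yl cation is attacked on its β-face, anti to the 3-benzyloxy and 2-aryl groups, which sets C4 (R, 3,4-trans), and the bond forms at the phenol carbon between OH and OBn, not at the more hindered carbon between the two OBn groups, in analogy to the C8 selectivity of benzylated flavan-3-ol nucleophiles, while the excess of 10 suppresses double alkylation.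

Step 8
Reactants: 12 3,4-bis(benzyloxy)benzaldehyde; 2 ethynylmagnesium bromide
Product: 13 rac-1-[3,4-bis(benzyloxy)phenyl]prop-2-yn-1-ol
Conditions: HC≡CMgBr (1.3 equiv), THF, 0 °C to rt; aq. NH4Cl
Reagents that add atoms: none
Why: Grignard addition as in step 1; the racemate is used because this carbon becomes the stereolabile C2 of ketone 15.

Step 9
Reactants: 11 3,5-bis(benzyloxy)-2-{(2R,3R,4R)-3,7-bis(benzyloxy)-2-[4-(benzyloxy)phenyl]chroman-4-yl}phenol; 13 rac-1-[3,4-bis(benzyloxy)phenyl]prop-2-yn-1-ol
Product: 14 (2R,3R,4R)-3,7-bis(benzyloxy)-2-[4-(benzyloxy)phenyl]-4-[2,4-bis(benzyloxy)-6-({1-[3,4-bis(benzyloxy)phenyl]prop-2-yn-1-yl}oxy)phenyl]chromane, both configurations at the propargylic carbon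
Conditions: PPh3, DIAD, THF/toluene, 0 °C to rt
Reagents that add atoms: none
Why: Mitsunobu etherification of the only free hydroxyl (the phenol) with the propargylic alcohol; both configurations at the new centre are acceptable because this carbon becomes the stereolabile C2 of ketone 15.

Step 10
Reactants: 14 aryl 1-arylpropargyl ether (both propargylic epimers)
Product: 15 5,7-bis(benzyloxy)-2-[3,4-bis(benzyloxy)phenyl]-8-{(2R,3R,4R)-3,7-bis(benzyloxy)-2-[4-(benzyloxy)phenyl]chroman-4-yl}chroman-3-one, both configurations at C2 of the chromanone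
Conditions: Me4tBuXPhosAuNTf2 (5–10 mol%), 2,6-dichloropyridine N-oxide (1.5 equiv), DCE, rt
Reagents that add atoms: 2,6-dichloropyridine N-oxide, [O-][n+]1c(Cl)cccc1Cl
Why: The cationic gold(I) centre activates the terminal alkyne of 14, the N-oxide adds to the internal alkyne carbon and loses 2,6-dichloropyridine, and the resulting α-oxo gold carbene already has the old internal carbon as the C3 carbonyl and the old terminal carbon (future C4) as a strongly electrophilic carbene. The closest known reaction type is the gold-catalysed oxidation of aryl propargyl ethers to chroman-3-ones, which runs through this carbene and its capture by the aryl ring. The pyran ring closes by C4–C4a bond formation, an intramolecular Friedel–Crafts-type attack of the arene on the carbene carbon through a six-membered transition state (6-exo, the C=Au bond lying outside the forming ring), followed by rearomatisation and protodeauration that turn the carbene carbon into the C4 methylene. No stereocentre is created; the propargylic carbon becomes C2 next to the new ketone and thus epimerisable, so both epimers of 14 should converge on one stereolabile ketone whose configuration is settled in step 11. The step needs site selectivity in the carbene capture and chemoselectivity for oxidation over direct 6-endo hydroarylation of the alkyne: the first is secured by the substrate, because the second carbon ortho to the ether oxygen (C8) carries the upper flavanyl unit and the free one (C4a) is ortho/para to three oxygen substituents, the second by the bulky biarylphosphine ligand and the excess of N-oxide.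

Step 11
Reactants: 15 flavan-3-one (both C2 epimers)
Product: 16 (2R,3R)-5,7-bis(benzyloxy)-2-[3,4-bis(benzyloxy)phenyl]-8-{(2R,3R,4R)-3,7-bis(benzyloxy)-2-[4-(benzyloxy)phenyl]chroman-4-yl}chroman-3-ol (hepta-O-benzyl target)
Conditions: trans-RuCl2[(S)-XylBINAP][(S)-DAIPEN] (2 mol%), t-BuOK (10 mol%), H2 (10 atm), i-PrOH/toluene, 25 °C
Reagents that add atoms: none
Why: Noyori asymmetric hydrogenation with dynamic kinetic resolution as in step 4: base-mediated epimerisation at C2 of the lower unit interconverts the two ketone epimers, and the chiral Ru catalyst reduces the (2R)-epimer with hydride delivery trans to the 2-aryl group, so that C2 (R) and C3 (R, cis) are set under catalyst control while the non-enolisable upper-unit stereocentres stay untouched.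

Step 12
Reactants: 16 hepta-O-benzyl target
Product: 17 (2R,3R)-2-(3,4-dihydroxyphenyl)-8-[(2R,3R,4R)-3,7-dihydroxy-2-(4-hydroxyphenyl)chroman-4-yl]chroman-3,5,7-triol (CNP0118995.2)
Conditions: H2 (1 atm), 20% Pd(OH)2/C, THF/MeOH/H2O, rt
Reagents that add atoms: none
Why: Hydrogenolysis over Pearlman's catalyst cleaves all seven benzyl ethers (six aryl, one secondary alkyl) under conditions that leave the pyran C–O bonds, the interflavan bond and all stereocentres untouched.

**Compound list**

1 | 4-(benzyloxy)benzaldehyde | O=Cc1ccc(OCc2ccccc2)cc1 | starting material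
2 | ethynylmagnesium bromide | C#C[Mg]Br | starting material
3 | rac-1-[4-(benzyloxy)phenyl]prop-2-yn-1-ol | OC(C#C)c1ccc(OCc2ccccc2)cc1 | intermediate
4 | 3-(benzyloxy)phenol | Oc1cccc(OCc2ccccc2)c1 | starting material
5 | rac-1-(benzyloxy)-3-({1-[4-(benzyloxy)phenyl]prop-2-yn-1-yl}oxy)benzene | C#CC(Oc1cccc(OCc2ccccc2)c1)c1ccc(OCc2ccccc2)cc1 | intermediate
6 | rac-7-(benzyloxy)-2-[4-(benzyloxy)phenyl]chroman-3-one | O=C1Cc2ccc(OCc3ccccc3)cc2OC1c1ccc(OCc2ccccc2)cc1 | intermediate
7 | (2R,3R)-7-(benzyloxy)-2-[4-(benzyloxy)phenyl]chroman-3-ol | O(Cc5ccccc5)c1ccc([C@H]2Oc3cc(OCc5ccccc5)ccc3C[C@H]2O)cc1 | intermediate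
8 | (2R,3R)-3,7-bis(benzyloxy)-2-[4-(benzyloxy)phenyl]chromane | O(Cc5ccccc5)c1ccc([C@H]2Oc3cc(OCc5ccccc5)ccc3C[C@H]2OCc5ccccc5)cc1 | intermediate
9 | 3,7-bis(benzyloxy)-2-[4-(benzyloxy)phenyl]-4-(2-ethoxyethoxy)chromane, 2,3-cis-3,4-trans (4β-ether) | O(Cc5ccccc5)c1ccc([C@H]2Oc3cc(OCc5ccccc5)ccc3[C@H](OCCOCC)[C@H]2OCc5ccccc5)cc1 | intermediate
10 | 3,5-bis(benzyloxy)phenol | Oc1cc(OCc2ccccc2)cc(OCc2ccccc2)c1 | starting material
11 | 3,5-bis(benzyloxy)-2-{(2R,3R,4R)-3,7-bis(benzyloxy)-2-[4-(benzyloxy)phenyl]chroman-4-yl}phenol | O(Cc5ccccc5)c1ccc([C@H]2Oc3cc(OCc5ccccc5)ccc3[C@H](c3c(OCc5ccccc5)cc(OCc5ccccc5)cc3O)[C@H]2OCc5ccccc5)cc1 | intermediate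
12 | 3,4-bis(benzyloxy)benzaldehyde | O=Cc1ccc(OCc2ccccc2)c(OCc2ccccc2)c1 | starting material
13 | rac-1-[3,4-bis(benzyloxy)phenyl]prop-2-yn-1-ol | OC(C#C)c1ccc(OCc2ccccc2)c(OCc2ccccc2)c1 | intermediate
14 | (2R,3R,4R)-3,7-bis(benzyloxy)-2-[4-(benzyloxy)phenyl]-4-[2,4-bis(benzyloxy)-6-({1-[3,4-bis(benzyloxy)phenyl]prop-2-yn-1-yl}oxy)phenyl]chromane, both propargylic epimers (centre left undefined) | O(Cc5ccccc5)c1ccc([C@H]2Oc3cc(OCc5ccccc5)ccc3[C@H](c3c(OCc5ccccc5)cc(OCc5ccccc5)cc3OC(C#C)c3ccc(OCc5ccccc5)c(OCc5ccccc5)c3)[C@H]2OCc5ccccc5)cc1 | intermediate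
15 | 5,7-bis(benzyloxy)-2-[3,4-bis(benzyloxy)phenyl]-8-{(2R,3R,4R)-3,7-bis(benzyloxy)-2-[4-(benzyloxy)phenyl]chroman-4-yl}chroman-3-one, both C2 epimers (centre left undefined) | O(Cc5ccccc5)c1ccc([C@H]2Oc3cc(OCc5ccccc5)ccc3[C@H](c3c(OCc5ccccc5)cc(OCc5ccccc5)c4c3OC(c3ccc(OCc5ccccc5)c(OCc5ccccc5)c3)C(=O)C4)[C@H]2OCc5ccccc5)cc1 | intermediate
16 | (2R,3R)-5,7-bis(benzyloxy)-2-[3,4-bis(benzyloxy)phenyl]-8-{(2R,3R,4R)-3,7-bis(benzyloxy)-2-[4-(benzyloxy)phenyl]chroman-4-yl}chroman-3-ol | O(Cc5ccccc5)c1ccc([C@H]2Oc3cc(OCc5ccccc5)ccc3[C@H](c3c(OCc5ccccc5)cc(OCc5ccccc5)c4c3O[C@H](c3ccc(OCc5ccccc5)c(OCc5ccccc5)c3)[C@H](O)C4)[C@H]2OCc5ccccc5)cc1 | intermediate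
17 | (2R,3R)-2-(3,4-dihydroxyphenyl)-8-[(2R,3R,4R)-3,7-dihydroxy-2-(4-hydroxyphenyl)chroman-4-yl]chroman-3,5,7-triol, epiguibourtinidol-(4β→8)-epicatechin | Oc1ccc([C@H]2Oc3cc(O)ccc3[C@H](c3c(O)cc(O)c4c3O[C@H](c3ccc(O)c(O)c3)[C@H](O)C4)[C@H]2O)cc1 | target

**Step count and risks**

Total step count: 12. Longest linear sequence: 11 steps (steps 1–7 and 9–12; step 8 is a one-step branch).

The three steps most likely to fail:

1. Step 10 (key step). The very electron-rich lower aryl ring may add directly to the gold-activated alkyne (6-endo hydroarylation) faster than the N-oxide does, so that the alkyne is consumed without oxygen transfer. The fallback turns this competing process into the route. It sets out from 14: PtCl4 or Ph3PAuNTf2 without oxidant (DCE, rt) should give the 2-aryl-2H-chromene (flav-3-ene) F1. Hydroboration–oxidation (BH3·THF, then H2O2/NaOH), with boron adding at C3 anti to the 2-aryl group, should give the 2,3-trans-flavan-3-ol F2. Dess–Martin oxidation (CH2Cl2, rt) then brings the sequence back to the route at ketone 15.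

2. Step 11. Epimerisation at C2 may be slower than hydrogenation, or the catalyst may discriminate poorly between the two ketone epimers, so that the lower unit is not funnelled into one configuration. The fallback sets out from 15 and replaces catalyst control by substrate control plus separation. L-Selectride (THF, −78 °C) should reduce each C2 epimer anti to its 2-aryl group and give 16 together with its lower-unit (2S,3S)-cis diastereomer F3. The two are diastereomers and are separated by chromatography. F3 is returned to 15 by Dess–Martin oxidation and DBU equilibration, and the sequence comes back to the route at 16.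

3. Step 9. The alkoxyphosphonium ion of the electron-rich propargylic alcohol may ionise, leading to C-alkylation of the phloroglucinol-type ring or to elimination, and O-alkylation of the hindered phenol may be slow. The fallback sets out from 13 and changes the mode of activation: ClCO2Me/pyridine (CH2Cl2, 0 °C) gives the propargylic methyl carbonate F4. Copper-catalysed propargylic etherification of phenol 11 (CuOTf·½C6H6, pybox ligand, i-Pr2NEt, MeOH/THF, 0 °C), through a copper allenylidene that is attacked at its γ-carbon by the phenoxide oxygen, comes back to the route at 14.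

**Further compounds**

F1 | step 10 | 5,7-bis(benzyloxy)-2-[3,4-bis(benzyloxy)phenyl]-8-{(2R,3R,4R)-3,7-bis(benzyloxy)-2-[4-(benzyloxy)phenyl]chroman-4-yl}-2H-chromene, both C2 epimers (centre left undefined) | O(Cc5ccccc5)c1ccc([C@H]2Oc3cc(OCc5ccccc5)ccc3[C@H](c3c(OCc5ccccc5)cc(OCc5ccccc5)c4c3OC(c3ccc(OCc5ccccc5)c(OCc5ccccc5)c3)C=C4)[C@H]2OCc5ccccc5)cc1
F2 | step 10 | 2,3-trans-5,7-bis(benzyloxy)-2-[3,4-bis(benzyloxy)phenyl]-8-{(2R,3R,4R)-3,7-bis(benzyloxy)-2-[4-(benzyloxy)phenyl]chroman-4-yl}chroman-3-ol, both trans isomers of the lower unit (its two centres left undefined) | O(Cc5ccccc5)c1ccc([C@H]2Oc3cc(OCc5ccccc5)ccc3[C@H](c3c(OCc5ccccc5)cc(OCc5ccccc5)c4c3OC(c3ccc(OCc5ccccc5)c(OCc5ccccc5)c3)C(O)C4)[C@H]2OCc5ccccc5)cc1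
F3 | step 11 | (2S,3S)-5,7-bis(benzyloxy)-2-[3,4-bis(benzyloxy)phenyl]-8-{(2R,3R,4R)-3,7-bis(benzyloxy)-2-[4-(benzyloxy)phenyl]chroman-4-yl}chroman-3-ol | O(Cc5ccccc5)c1ccc([C@H]2Oc3cc(OCc5ccccc5)ccc3[C@H](c3c(OCc5ccccc5)cc(OCc5ccccc5)c4c3O[C@@H](c3ccc(OCc5ccccc5)c(OCc5ccccc5)c3)[C@@H](O)C4)[C@H]2OCc5ccccc5)cc1
F4 | step 9 | rac-1-[3,4-bis(benzyloxy)phenyl]prop-2-yn-1-yl methyl carbonate | COC(=O)OC(C#C)c1ccc(OCc2ccccc2)c(OCc2ccccc2)c1
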